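**Strategy.** In furo[3,2-b]furan numbering (O1 lactone oxygen, O4 ether oxygen), the oxolane ring O4–C5–C6–C6a–C3a is cut at C5–C6 and C6a–C3a. What remains is an ether oxygen flanked by two carbons plus the two-carbon unit C6–C6a, whose C6a carries oxygen. Read with the lactone oxygen as the Baeyer–Villiger trace of an acetyl group, this is the retron of a Prins–pinacol rearrangement. A 4-isopropenyl-1,3-dioxolane, the ketal of 12-phenyldodecan-2-one with an (R)-malic acid-derived diol, is therefore built first. SnCl4 should rearrange it into the 3-acetyloxolane, forming both C–C bonds and setting all three stereocentres at once.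

Key step: step 5

Remark: 11-phenylundecanoic acid and (R)-malic acid are taken as commercial; the carbinol carbon made in step 3 and the ketal carbon made in step 4 form as epimer mixtures and are left undefined in the SMILES, because step 5 turns the first into a carbonyl carbon and sets the second.

**Step 1**
Reactants: 1 11-phenylundecanoic acid
Product: 2 12-phenyldodecan-2-one
Conditions: MeLi (2.2 equiv), THF, 0 °C → rt; then aq. HCl
Reagents that add atoms: methyllithium, C[Li]
Why: Addition of MeLi to the lithium carboxylate gives a geminal dilithium alkoxide that survives until aqueous work-up, the standard conversion of a carboxylic acid into a methyl ketone; no stereocentre is involved.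

**Step 2**
Reactants: 3 (R)-malic acid
Product: 4 2-[(4R)-2,2-dimethyl-5-oxo-1,3-dioxolan-4-yl]acetic acid
Conditions: 2,2-dimethoxypropane (excess), p-TsOH (cat.), rt
Reagents that add atoms: 2,2-dimethoxypropane, COC(C)(C)OC
Why: Acid-catalysed acetalisation of the α-hydroxy acid unit should give the five-membered 1,3-dioxolan-4-one in preference to the six-membered alternative, which differentiates the two carboxyl groups without touching the stereocentre.

**Step 3**
Reactants: 4 2-[(4R)-2,2-dimethyl-5-oxo-1,3-dioxolan-4-yl]acetic acid
Product: 8 (4R)-4-hydroxy-5-methyl-5-(prop-1-en-2-yl)oxolan-2-one (C5 epimers), via lactol adduct 5 (not isolated), via keto acid 6 (not isolated), via dihydroxy acid 7 (not isolated)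
Conditions: MeLi (2.05 equiv), THF, −78 °C; then isopropenylmagnesium bromide (3.5 equiv), −78 → 0 °C; then 1 M HCl, rt
Reagents that add atoms: methyllithium, C[Li]; isopropenylmagnesium bromide, CC(=C)[Mg]Br
Why: At −78 °C the acylal-type dioxolanone carbonyl should take up one MeLi to give a tetrahedral alkoxide that holds until warming (organolithium mono-addition to a lactone, the carboxylate being inert), its collapse releases acetone and the α-alkoxido methyl ketone, which the Grignard reagent captures by chelation-controlled 1,2-addition, and acidification lactonises the γ-hydroxy acid; the (R) carbinol centre comes unchanged from malic acid and the new tertiary centre needs no control.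

**Step 4**
Reactants: 2 12-phenyldodecan-2-one; 8 (4R)-4-hydroxy-5-methyl-5-(prop-1-en-2-yl)oxolan-2-one
Product: 10 methyl 2-[(5R)-2,4-dimethyl-2-(10-phenyldecyl)-4-(prop-1-en-2-yl)-1,3-dioxolan-5-yl]acetate (epimers at C2 and C4), via dimethyl ketal 9 (not isolated)
Conditions: 2 (1.5 equiv), HC(OMe)3, MeOH, CSA (cat.), rt, volatiles removed; then 8, CSA (cat.), CH2Cl2, 5 Å MS, rt
Reagents that add atoms: trimethyl orthoformate, COC(OC)OC; methanol, CO
Why: Acid-catalysed ketal exchange at the free secondary hydroxyl and opening of the lactone by the methanol that the exchange releases should be pulled to the dioxolane ester because the tertiary hydroxyl is trapped intramolecularly (transketalisation, as in the usual one-pot conversion of 3-hydroxy-γ-butyrolactone into its acetonide methyl ester); the (R) centre is not touched.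

**Step 5**
Reactants: 10 methyl 2-[(5R)-2,4-dimethyl-2-(10-phenyldecyl)-4-(prop-1-en-2-yl)-1,3-dioxolan-5-yl]acetate
Product: 13 methyl 2-[(2R,3R,5S)-3-acetyl-3,5-dimethyl-5-(10-phenyldecyl)oxolan-2-yl]acetate, via oxocarbenium ion 11 (not isolated), via oxan-4-yl cation 12 (not isolated)
Conditions: SnCl4 (2.5 equiv), CH2Cl2, −78 → −20 °C; then H2O
Reagents that add atoms: none
Why: SnCl4 should open the ketal at the tertiary allylic oxygen to give oxocarbenium ion 11, whose isopropenyl CH2 attacks the oxocarbenium carbon (C5–C6 bond of the target) to give the tertiary cation 12, and a pinacol 1,2-shift of the oxygen-bearing CH from the carbinol carbon to the cationic carbon (C6a–C3a bond) then contracts the oxane to the oxolane and turns the carbinol carbon into the acetyl group. The closest known reaction type is the Lewis acid-promoted Prins–pinacol rearrangement of 4-alkenyl-1,3-dioxolanes to 3-acyltetrahydrofurans. The oxolane ring is closed by a 6-endo-trig Prins cyclisation through a chair transition state followed by ring contraction through the 1,2-alkyl shift. C2 of 13 keeps the (R) configuration of malic acid because the migrating carbon shifts with retention; C3 is set by the chair, in which the equatorial CH2CO2Me group ends cis to the acetyl group; C5 is set by the oxocarbenium geometry, the 10-phenyldecyl group taking the position anti to the ring-oxygen substituent (equatorial) and methyl the syn (axial) one, which places the chain cis to CH2CO2Me. The step needs the Prins–pinacol path to outrun the 2-oxonia-Cope path, which the tertiary cation from the isopropenyl group should secure, and it needs discrimination between methyl and the primary alkyl chain at the ketal carbon, which rests only on their size difference and is the weak point.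

**Step 6**
Reactants: 13 methyl 2-[(2R,3R,5S)-3-acetyl-3,5-dimethyl-5-(10-phenyldecyl)oxolan-2-yl]acetate
Product: 14 methyl 2-[(2R,3R,5S)-3-acetoxy-3,5-dimethyl-5-(10-phenyldecyl)oxolan-2-yl]acetate
Conditions: mCPBA (3 equiv), CH2Cl2, 0 °C → rt
Reagents that add atoms: mCPBA, OOC(=O)c1cccc(Cl)c1
Why: Baeyer–Villiger oxidation, in which the quaternary ring carbon should migrate in preference to methyl and with retention, so the acetoxy group stays cis to the CH2CO2Me group.

**Step 7**
Reactants: 14 methyl 2-[(2R,3R,5S)-3-acetoxy-3,5-dimethyl-5-(10-phenyldecyl)oxolan-2-yl]acetate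
Product: 16 plakortolide ether, (3aR,5S,6aR)-5,6a-dimethyl-5-(10-phenyldecyl)tetrahydrofuro[3,2-b]furan-2(3H)-one, via hydroxy ester 15 (not isolated)
Conditions: NaOMe (0.3 equiv), MeOH, rt; then aq. NH4Cl
Reagents that add atoms: none
Why: Base-catalysed transesterification frees the tertiary alkoxide, which should close 5-exo-trig onto the cis methyl ester to the cis-fused γ-lactone; a reversible retro-oxa-Michael opening at C3a would re-close to the same cis-fused ring, so no stereocentre is at risk.

**Compound list**
1 | 11-phenylundecanoic acid | OC(=O)CCCCCCCCCCc1ccccc1 | starting material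
2 | 12-phenyldodecan-2-one | CC(=O)CCCCCCCCCCc1ccccc1 | intermediate
3 | (R)-malic acid | OC(=O)C[C@@H](O)C(O)=O | starting material
4 | 2-[(4R)-2,2-dimethyl-5-oxo-1,3-dioxolan-4-yl]acetic acid | OC(=O)C[C@H]1OC(C)(C)OC1=O | intermediate
5 | 2-[(4R)-5-hydroxy-2,2,5-trimethyl-1,3-dioxolan-4-yl]acetic acid (lactol adduct, present as its dilithium salt) | OC(=O)C[C@H]1OC(C)(C)OC1(C)O | intermediate
6 | (3R)-3-hydroxy-4-oxopentanoic acid (keto acid, present as its salt) | OC(=O)C[C@@H](O)C(C)=O | intermediate
7 | (3R)-3,4-dihydroxy-4,5-dimethylhex-5-enoic acid (C4 epimers, present as its salt) | OC(=O)C[C@@H](O)C(C)(O)C(C)=C | intermediate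
8 | (4R)-4-hydroxy-5-methyl-5-(prop-1-en-2-yl)oxolan-2-one (C5 epimers) | O=C1C[C@@H](O)C(C)(C(C)=C)O1 | intermediate
9 | 2,2-dimethoxy-12-phenyldodecane | COC(C)(CCCCCCCCCCc1ccccc1)OC | intermediate
10 | methyl 2-[(5R)-2,4-dimethyl-2-(10-phenyldecyl)-4-(prop-1-en-2-yl)-1,3-dioxolan-5-yl]acetate (epimers at C2 and C4) | COC(=O)C[C@H]1OC(C)(CCCCCCCCCCc2ccccc2)OC1(C)C(C)=C | intermediate
11 | ring-opened oxocarbenium ion of 10, (R) at the oxygen-bearing CH (tin-bound tertiary alkoxide drawn as O−) | C=C(C)C(C)([O-])[C@@H](CC(=O)OC)[O+]=C(C)CCCCCCCCCCc1ccccc1 | intermediate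
12 | tertiary oxan-4-yl cation from the Prins closure, 2-methyl and 6-CH2CO2Me trans, 2-(10-phenyldecyl) and 6-CH2CO2Me cis (tin-bound alkoxide drawn as O−) | C[C+]1C[C@](C)(CCCCCCCCCCc2ccccc2)O[C@H](CC(=O)OC)C1(C)[O-] | intermediate
13 | methyl 2-[(2R,3R,5S)-3-acetyl-3,5-dimethyl-5-(10-phenyldecyl)oxolan-2-yl]acetate | C[C@]1(CCCCCCCCCCc2ccccc2)C[C@@](C)(C(C)=O)[C@@H](CC(=O)OC)O1 | intermediate
14 | methyl 2-[(2R,3R,5S)-3-acetoxy-3,5-dimethyl-5-(10-phenyldecyl)oxolan-2-yl]acetate | C[C@]1(CCCCCCCCCCc2ccccc2)C[C@@](C)(OC(C)=O)[C@@H](CC(=O)OC)O1 | intermediate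
15 | methyl 2-[(2R,3R,5S)-3-hydroxy-3,5-dimethyl-5-(10-phenyldecyl)oxolan-2-yl]acetate | C[C@]1(CCCCCCCCCCc2ccccc2)C[C@@](C)(O)[C@@H](CC(=O)OC)O1 | intermediate
16 | plakortolide ether, (3aR,5S,6aR)-5,6a-dimethyl-5-(10-phenyldecyl)tetrahydrofuro[3,2-b]furan-2(3H)-one | C[C@]1(CCCCCCCCCCc2ccccc2)C[C@@]2(C)OC(=O)C[C@H]2O1 | target

**Count.** Total steps: 7. Longest linear sequence: 6 steps (3 → 16, steps 2 to 7); the ketone branch (step 1) joins at step 4.

**Steps most likely to fail**

Step 5. The oxocarbenium ion may form without enough discrimination between methyl and the unbranched chain, so that both faces of the ketal carbon react and the C5 epimer of 13 accompanies it. The fallback sets out from 2 and 8 and comes back at 13. Ketone 2 is brominated on its more substituted side (Br2, AcOH) to 3-bromo-12-phenyldodecan-2-one F1. HC(OMe)3, MeOH and CSA convert this into its dimethyl ketal 3-bromo-2,2-dimethoxy-12-phenyldodecane F2, which is exchanged with 8 as in step 4 to the bromo dioxolane methyl 2-[(5R)-2-(1-bromo-10-phenyldecyl)-2,4-dimethyl-4-(prop-1-en-2-yl)-1,3-dioxolan-5-yl]acetate F3. The ketal carbon now carries methyl against a secondary, bromine-bearing carbon, a size difference that should fix the oxocarbenium geometry. SnCl4 as in step 5 should then give the bromo keto ester methyl 2-[(2R,3R,5R)-3-acetyl-5-(1-bromo-10-phenyldecyl)-3,5-dimethyloxolan-2-yl]acetate F4, and Bu3SnH, AIBN, PhH, 80 °C removes the bromine to give 13.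

Step 3. MeLi may add twice to the dioxolanone carbonyl, or deprotonate its α-carbon with loss of configuration at the carbinol centre. The fallback sets out from 4 and comes back at 8. Compound 4 is opened with MeNHOMe·HCl, i-PrMgCl, THF, −20 °C to the Weinreb amide (3R)-3-hydroxy-4-[methoxy(methyl)amino]-4-oxobutanoic acid F5 with loss of acetone. MeMgBr then stops at the chelated adduct and gives keto acid 6 on work-up, now isolated. Isopropenylmagnesium bromide followed by acidification gives 8 through 7.

Step 4. The acid that lactone opening needs may ionise the tertiary allylic C–O bond, or the exchange equilibrium may stay on the lactone side. The fallback sets out from 8 and comes back at 10. Compound 8 is saponified with NaOH (1.0 equiv), THF/H2O, and the sodium salt of 7 is alkylated with MeI in DMF, without acid, to the diol ester methyl (3R)-3,4-dihydroxy-4,5-dimethylhex-5-enoate F6. F6 is ketalised at once with isolated 9, PPTS (cat.), CH2Cl2, 5 Å MS to give 10.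

**Further compounds**
F1 | step 5 | 3-bromo-12-phenyldodecan-2-one | CC(=O)C(Br)CCCCCCCCCc1ccccc1
F2 | step 5 | 3-bromo-2,2-dimethoxy-12-phenyldodecane | COC(C)(OC)C(Br)CCCCCCCCCc1ccccc1
F3 | step 5 | methyl 2-[(5R)-2-(1-bromo-10-phenyldecyl)-2,4-dimethyl-4-(prop-1-en-2-yl)-1,3-dioxolan-5-yl]acetate | COC(=O)C[C@H]1OC(C)(C(Br)CCCCCCCCCc2ccccc2)OC1(C)C(C)=C
F4 | step 5 | methyl 2-[(2R,3R,5R)-3-acetyl-5-(1-bromo-10-phenyldecyl)-3,5-dimethyloxolan-2-yl]acetate (epimers at CHBr) | C[C@]1(C(Br)CCCCCCCCCc2ccccc2)C[C@@](C)(C(C)=O)[C@@H](CC(=O)OC)O1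
F5 | step 3 | (3R)-3-hydroxy-4-[methoxy(methyl)amino]-4-oxobutanoic acid | CON(C)C(=O)[C@H](O)CC(O)=O
F6 | step 4 | methyl (3R)-3,4-dihydroxy-4,5-dimethylhex-5-enoate (C4 epimers) | COC(=O)C[C@@H](O)C(C)(O)C(C)=C
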